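All runs come from a simulation for an exercise, noise included.

24.5 % of the substrate consumed had appeared as target by the last readings of the zeta and alpha runs. I called this fraction, target formed over substrate consumed, the capture share (the selectivity), and I carried it to the new flasks.

in all of them: substrate 10 mM; free catalyst 0.18 mM
- zeta: partner 31 mM; run made earlier
- alpha: partner 290 mM; run made earlier
- noon: partner 25.0 mM; time 15 h
- dawn: partner 50.0 mM; time 15 h
- spring: partner 100 mM; time 15 h
- midnight: partner 200 mM; time 15 h

| run | time / h | target / % | substrate / % |
|---|---|---|---|
| zeta | 3.00 | 1.1 | 92.4 |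
| zeta | 6.00 | 3.4 | 85.0 |
| zeta | 10.0 | 7.8 | 76.4 |
| zeta | 12.0 | 6.6 | 73.3 |
| zeta | 15.0 | 7.7 | 67.6 |
| alpha | 1.33 | 0 | 96.9 |
| alpha | 4.00 | 2.1 | 90.4 |
| alpha | 8.00 | 5.2 | 80.3 |
| alpha | 10.0 | 6.5 | 78.1 |
| alpha | 15.0 | 8.1 | 68.0 |

(each reading ± 0.5 percentage points)

- the earlier runs were read with a standard deviation of 0.5 percentage points
- a reading or a percentage of target counts all its forms, free or not
- "hardly changes" means that all values lie within two and a half points (for a concentration: within two and a half percent of the largest)

* amount of target at the end, in percent of the substrate charged for noon, dawn, spring, midnight, in this order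
* the course of these numbers from the first flask to the last (rises all the way / hardly changes / falls, then rises / falls all the way / rises, then falls)

I kept the books on substrate, the limiting reagent, since its charge is smaller than the partner's. At 15.0 h they read, in percent of the substrate charged:

zeta: substrate left 67.6 %, target 7.7 %, not found 24.7 %

alpha: substrate left 68.0 %, target 8.1 %, not found 23.9 %

Neither book closed on what was read, so something unseen held the last entry. Yet a factor of 9.35 in partner moved target by 0.4 percentage points, less than the scatter of 0.5 points. I therefore took the same loss of substrate for the new flasks and went round twice.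

First round, substrate gone: 32.2 %; times the capture share, target: 7.90 %

Second round, noon, the leanest flask, reckoned by my own assumption at one partner spent per substrate gone: partner lost 12.9 %, leaving 21.8 mM

Scaling the earlier difference on the logarithm of partner, the step from zeta's charge down to that floor took off 0.063 points, less than the scatter. So I kept 7.90 % for noon, dawn, spring and midnight, a row that hardly changes.

The forecast gave 7.8 %, 8 %, 8 % and 8 %, hardly changes, setting noon slightly apart, “so it could be marginally lower”, where I had one value for the row.

The flasks gave 7.56 %, 7.65 %, 7.68 % and 7.70 %: hardly changes.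

    substrate + free catalyst ⇌ free catalyst + open intermediate (K = 1.10, k = 0.0430 M⁻¹ s⁻¹)
    free catalyst + open intermediate ⇌ catalyst intermediate (K = 300 M⁻¹, k = 0.280 M⁻¹ s⁻¹)
    partner + catalyst intermediate → free catalyst + target (k = 1.30 M⁻¹ s⁻¹)
    open intermediate → side product (k = 3.80 × 10⁻⁵ s⁻¹)
    target + free catalyst ⇌ isomer of the product + free catalyst, rate k5*[free catalyst]*[target] forward; the back reaction follows from the equilibrium constant (K = 3.50, k = 0.220 M⁻¹ s⁻¹)
    crystals ⇌ target, rate k6*(cs6 - [target]) while solid is left; crystals form when [target] > cs6 (solubility = 4.90 mM, k = 0.00330 s⁻¹)

Noon kept 68 % of its substrate at 15.0 h, and the capture share on that loss gives 7.84 % of target against the 7.56 % found. Midnight kept 68 %, which gives 7.94 % against 7.70 %. The largest single effect proven on that low share is the step from target to isomer of the product: in midnight, with that step taken away, target ends at 15.1 % instead of 7.70 %.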